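The data are calculated for substances that don't exist; the scatter is artificial.

What is left of the electrophile at the last reading is the number I carry forward, and in logarithms it turns into a rate.

| setting | ash | larch | alpha | delta |
|---|---|---|---|---|
| electrophile | 0.27 M | 0.20 M | 0.40 M | 0.40 M |
| protonated nucleophile | 3 equiv | 3 equiv | 3.00 equiv | 6.00 equiv |
| gas | 73 mM (held) | 73 mM (held) | 73 mM (held) | 73 mM (held) |
| remark | run made earlier | run made earlier |  |  |
| time |  |  | 10 d | 10 d |

| run | time / d | electrophile / % | target / % |
|---|---|---|---|
| ash | 0.250 | 98 | 0 |
| ash | 0.417 | 99 | 1 |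
| ash | 0.625 | 98 | 1 |
| ash | 1.04 | 91 | 5 |
| ash | 1.67 | 87 | 8 |
| ash | 2.50 | 84 | 14 |
| ash | 4.00 | 71 | 20 |
| larch | 0.250 | 98 | 1 |
| larch | 0.417 | 99 | 2 |
| larch | 0.625 | 93 | 2 |
| larch | 1.04 | 94 | 3 |
| larch | 1.67 | 90 | 6 |
| larch | 2.50 | 87 | 11 |
| larch | 4.00 | 72 | 23 |

(standard deviation of a reading: 2 percentage points)

- at the start none of the gas is in solution

1. part of the electrophile that has reacted at the end, alpha
2. part of the electrophile that has reacted at the end, delta
3. what raising the equivalents of protonated nucleophile from its lowest to its highest value here does to the part of the electrophile that has reacted (changes below 5 percentage points count as none) (no change / it falls / it rises)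

What do the two runs show? At 4.00 d the ash run has 71% of its electrophile left and the larch run 72%, from charges of 0.27 M and 0.20 M. That gap is smaller than the scatter of 2 percentage points, so at 3 equiv I treat these two charges as one curve in percent.

Put that in one number. I take the decade rate D, the powers of ten of electrophile lost per day, averaged over both last readings: 0.0364 d⁻¹. This treats the decay as pseudo-first-order, in base ten.

And alpha? It has the same 3.00 equiv, so over 10 d the exponent is 0.364. That leaves 43.3%, and my figure for the part reacted is 56.8%.

Where is that weak? D runs a straight line from the origin, yet the ash run still reads 98% at 0.625 d, and the gas starts with none in solution. If the rate is still climbing past 4.00 d, D reads low, so I hold my figure as a low one. Alpha's 0.40 M also lies outside both runs.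

Delta? Both runs stand at 3 equiv, so D says nothing about 6.00 equiv. I write the same figure for delta and guess a rise above it, as a protonated nucleophile may act as a store of nucleophile.

The forecast, which differs from mine, gives 52% for alpha, 52% for delta and no change, taking as its simplest reading “first order in electrophile and zero order in protonated nucleophile”.

Alpha has reacted 65.0% and delta 74.3%, so with more equivalents it rises, by 9.4 points; at 10.0 d delta holds 54.0% target and 20.3% side product, alpha 52.3% and 12.7%.

    electrophile + nucleophile → acid set free + target (k = 1.20 × 10⁻⁵ L mol⁻¹ s⁻¹)
    nucleophile + acid set free ⇌ protonated nucleophile, settled at all times (K = 13000 L mol⁻¹)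
    acid set free + free base ⇌ salt of the base, settled at all times (K = 74000 L mol⁻¹)
    electrophile + acid set free → side product (k = 1.70 × 10⁻⁴ L mol⁻¹ s⁻¹)
    gas ⇌ free base, rate k5*(csat - [free base]) (kL = 8.50 × 10⁻⁶ s⁻¹)

Over 10 d alpha's own decade rate comes to 0.0456 d⁻¹, higher than the 0.0364 d⁻¹ of the runs. In the neighbour flask, alpha read at 2.50 d, D gives 81.1% left, and that flask holds 81.1%.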